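Readings and results were generated by integration with constants of no real substance; the scatter is artificial.

If a colleague wants to know how long the chains of south and north end up, the first question is how many chains each flask begins, and no reading counts them.

all flasks: free monomer 1.5 M (fed, over 1.5 h)

| run | initiator | remark | time |
|---|---|---|---|
| maple | 0.91 mol% | run made earlier; the fed solution adds 0.20 times the starting volume |  |
| elm | 1.8 mol% | run made earlier; the fed solution adds 0.20 times the starting volume |  |
| ash | 2.3 mol% | run made earlier; the fed solution adds 0.20 times the starting volume |  |
| south | 1 mol% | the fed solution adds 0.20 times the starting volume | 2.0 h |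
| north | 3 mol% | the fed solution adds 0.20 times the starting volume | 2.0 h |

| run | time / min | monomer in chains / % | free monomer / % |
|---|---|---|---|
| maple | 15.0 | 0.1 | 15.3 |
| maple | 30.0 | 11.2 | 20.9 |
| maple | 50.0 | 35.6 | 20.3 |
| maple | 60.0 | 45.7 | 18.5 |
| maple | 80.0 | 70.2 | 16.7 |
| elm | 15.0 | 2.7 | 15.8 |
| elm | 30.0 | 17.0 | 14.7 |
| elm | 50.0 | 43.2 | 10.8 |
| elm | 60.0 | 55.1 | 10.9 |
| elm | 80.0 | 75.9 | 10.0 |
| ash | 15.0 | 3.0 | 13.1 |
| ash | 30.0 | 17.9 | 14.2 |
| ash | 50.0 | 43.6 | 9.4 |
| ash | 60.0 | 56.2 | 8.0 |
| ash | 80.0 | 79.1 | 7.7 |

(scatter of a reading: 1 percentage point)

- charges are per starting volume, the dose included; the dosed solution carries all of it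
- the average divides the monomer in chains by the number of chains begun, living and dead together
- the earlier runs do not show the number of chains; that part of a forecast is a guess
- percentages count the whole charge, also what has not yet gone in

1. which of the two ends with the longer chains by the average number of monomer units in a chain (chains begun, living or dead) ("neither" if they lie within 10%) (south / north / neither)
2. average number of monomer units in a chain (chains begun, living or dead) at the end, south
3. average number of monomer units in a chain (chains begun, living or dead) at the end, north

Question: what in the runs speaks of the chains at all? Answer: the free monomer, whose reading at 80.0 min stands higher in maple, at 16.7%, than in ash, at 7.7%, and maple was charged with less initiator than ash.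

Question: how do you reckon with that? Answer: I replace each curve by the mean of its readings, turn it into a concentration over the final volume and multiply by the dosing time, which for elm gives 14.0 M·min; this exposure, E, the free monomer concentration summed over time, comes to 20.6 M·min for maple and 11.8 M·min for ash, and I assume that the empty start the mean ignores offsets the tail after the feed.

Question: and what does E say? Answer: chains times E should be much the same wherever the charge has been taken up, so if all initiator began chains, E times loading would stand still, yet ash's product is 1.44 times maple's, a reading which says that ash has used a smaller share of its initiator, its initiator efficiency.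

Question: but ash is not north? Answer: no, and carrying that ratio over is my guess; with about 100 units for south, as at full use, I commit to 48.1 for north, which is more than the forecast's figure.

The forecast chose south, with 96 and 33, taking “If each initiator begins one chain” as its ground.

The flask gives south, with 99.6 and 42.5.

    free monomer → uncatalysed product (k = 0.00202 /min)
    free monomer + living end → monomer in chains + living end, rate k2*[living end]*[free monomer] (k = 6.44 /M/min)
    free monomer + initiator → living end + monomer in chains (k = 0.137 /M/min)
    monomer in chains → over-reaction product (k = 1.59 × 10⁻⁴ /min)

At the end north still holds 24% of its initiator and south 5.2%. The neighbour, north's recipe at 1.8 mol%, has elm's loading, and I take elm's E for it: with k3, the rate constant of free monomer + initiator, at 0.137 /M/min, the reckoned initiator left is 14.7%, and the neighbour holds 14%. With 96.6% of the free monomer charged standing as monomer in chains, the reckoned initiator used gives 62.9 units per chain, and the neighbour ends at 62.1.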